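**Retrosynthetic overview**
- The strategy rests on the dihydrofuran ring O1–C2–C3–C3a–C7a: C3 is a methine joining C6 of the 4-hydroxy-2-pyranone to C3a of the fused 2-pyranone (next to the enol-ether carbon C7a), which is the carbon a Knoevenagel condensation creates, and C2 is an isolated ArCH between O1 and C3.
- O1–C2 and C2–C3 are cut together in a formal [4+1] disconnection into the 1-oxadiene O=C7a–C3a=C3 (a 3-(pyranonylmethylidene)pyran-2,4-dione) and a chiral sulfonium benzylide as the one-carbon unit.
- The oxadiene is made in the same flask by Knoevenagel condensation (C3–C3a bond) of silyl-protected hispidin with a 4-alkoxy-2-pyranone-6-carbaldehyde and is held as its sulfinic acid adduct until base is added; protected hispidin comes from the dianion aldol of triacetic acid lactone with protected 3,4-dihydroxybenzaldehyde.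
- Ring order: both 2-pyranone rings are bought intact (triacetic acid lactone, used twice), the dihydrofuran ring is closed last in the [4+1] step, which also brings in the second catechol (3,4-dihydroxybenzaldehyde, used twice), and one fluoride treatment then removes every silicon group.

Key step: step 11

Assumption: the benzylide of the (2S,5S)-thiolanium salt is taken to react through the same ylide face as in its benzylidene transfer to aldehydes, which corresponds to (2S) here because aryl outranks C3 at the new centre (in an epoxide the ring carbon outranks aryl); if a first run showed the opposite sense, the enantiomeric sulfide from (2S,5S)-hexane-2,5-diol would be used with no other change.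

TBS = tert-butyldimethylsilyl; EDDA = ethylenediammonium diacetate.

Step 1
Reactants: 1 3,4-dihydroxybenzaldehyde
Product: 2 3,4-bis(TBS-oxy)benzaldehyde
Conditions: TBSCl (2.4 equiv), imidazole (5 equiv), DMF, 0 °C to rt
Reagents that add atoms: tert-butyldimethylsilyl chloride, CC(C)(C)[Si](C)(C)Cl
Why: Imidazole-promoted O-silylation of both phenols should give a non-enolisable aldehyde whose catechol is masked against base and oxidation for the rest of the route.

Step 2
Reactants: 3 4-hydroxy-6-methyl-2H-pyran-2-one (triacetic acid lactone); 2 3,4-bis(TBS-oxy)benzaldehyde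
Product: 4 racemic 6-{2-[3,4-bis(TBS-oxy)phenyl]-2-hydroxyethyl}-4-hydroxy-2H-pyran-2-one
Conditions: LiN(iPr)2 (LDA, 2.2 equiv), THF, −78 to −20 °C; then 2, −78 °C; aq. HCl to pH 3
Reagents that add atoms: none
Why: Aldol addition of the O,C7-dianion of the hydroxypyranone, which reacts at its more basic methyl-derived carbon, to the non-enolisable aldehyde should give the β-hydroxy adduct, whose racemic carbinol centre is removed in the next step.

Step 3
Reactants: 4 racemic aldol adduct
Product: 5 6-{(E)-2-[3,4-bis(TBS-oxy)phenyl]ethenyl}-4-hydroxy-2H-pyran-2-one (3',4'-bis-O-TBS hispidin)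
Conditions: TsOH·H2O (10 mol %), toluene (dilute), 70 °C
Reagents that add atoms: none
Why: Acid-catalysed E1 dehydration through the benzylic cation stabilised by the para-silyloxy group should give the conjugated E-styrylpyranone under thermodynamic control, with acid preferred to sulfonate activation because the acidic 4-OH would be sulfonylated as well and with dilution to suppress intermolecular benzylation at C3.

Step 4
Reactants: 3 4-hydroxy-6-methyl-2H-pyran-2-one
Product: 6 6-methyl-4-[2-(trimethylsilyl)ethoxy]-2H-pyran-2-one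
Conditions: TMSCH2CH2OH, PPh3, DIAD, THF, 0 °C to rt
Reagents that add atoms: 2-(trimethylsilyl)ethanol, C[Si](C)(C)CCO
Why: Mitsunobu O-alkylation of the acidic 4-hydroxyl (a vinylogous carboxylic acid) is an established route to 4-alkoxy-2-pyranones and blocks C3 of this ring as a Knoevenagel donor with a group that fluoride removes.

Step 5
Reactants: 6 6-methyl-4-[2-(trimethylsilyl)ethoxy]-2H-pyran-2-one
Product: 7 2-oxo-4-[2-(trimethylsilyl)ethoxy]-2H-pyran-6-carbaldehyde
Conditions: SeO2 (3 equiv), 1,4-dioxane, 150 °C, sealed tube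
Reagents that add atoms: selenium dioxide, O=[Se]=O
Why: Riley oxidation of the vinylogously activated 6-methyl group of a 4-alkoxy-2-pyranone to the 6-carbaldehyde is a known transformation that leaves the lactone and the vinylogous ester untouched.

Step 6
Reactants: 8 (2R,5R)-hexane-2,5-diol
Product: 9 (2R,5R)-hexane-2,5-diyl dimethanesulfonate
Conditions: MsCl (2.4 equiv), Et3N, CH2Cl2, 0 °C
Reagents that add atoms: methanesulfonyl chloride, CS(=O)(=O)Cl
Why: Sulfonylation takes place at oxygen only, so both stereocentres are carried over unchanged into a bis-electrophile.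

Step 7
Reactants: 9 (2R,5R)-hexane-2,5-diyl dimethanesulfonate
Product: 10 (2S,5S)-2,5-dimethylthiolane
Conditions: Na2S·9H2O, EtOH, rt
Reagents that add atoms: disodium sulfide (Na2S), [Na+].[Na+].[S-2]
Why: Two successive SN2 displacements by sulfur (intermolecular, then 5-exo-tet) invert both carbons and should give the C2-symmetric trans-thiolane.

Step 8
Reactants: 2 3,4-bis(TBS-oxy)benzaldehyde
Product: 11 [3,4-bis(TBS-oxy)phenyl]methanol
Conditions: NaBH4, THF/EtOH, 0 °C
Reagents that add atoms: none
Why: Borohydride reduction of the aldehyde is fast at 0 °C, and the aryl silyl ethers should survive the brief cold treatment.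

Step 9
Reactants: 11 [3,4-bis(TBS-oxy)phenyl]methanol
Product: 12 4-(bromomethyl)-1,2-bis(TBS-oxy)benzene
Conditions: CBr4, PPh3, CH2Cl2, 0 °C
Reagents that add atoms: carbon tetrabromide, BrC(Br)(Br)Br
Why: Appel bromination converts the benzylic alcohol under neutral conditions that the silyl ethers tolerate, and the reactive bromide is used at once.

Step 10
Reactants: 12 4-(bromomethyl)-1,2-bis(TBS-oxy)benzene; 10 (2S,5S)-2,5-dimethylthiolane
Product: 13 (2S,5S)-1-[3,4-bis(TBS-oxy)benzyl]-2,5-dimethylthiolan-1-ium tetrafluoroborate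
Conditions: 10 (1.5 equiv), AgBF4, CH2Cl2, 0 °C to rt, dark
Reagents that add atoms: silver tetrafluoroborate, [Ag+].F[B-](F)(F)F
Why: S-alkylation of the sulfide by the electron-rich benzyl bromide is driven by precipitation of AgBr, and the C2 symmetry of the thiolane makes its two sulfur lone pairs equivalent, so one salt forms and sulfur is not a stereocentre.

Step 11
Reactants: 5 3',4'-bis-O-TBS hispidin; 7 2-oxo-4-[2-(trimethylsilyl)ethoxy]-2H-pyran-6-carbaldehyde; 13 (2S,5S)-1-[3,4-bis(TBS-oxy)benzyl]-2,5-dimethylthiolan-1-ium tetrafluoroborate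
Product: 17 (2S,3S)-2-[3,4-bis(TBS-oxy)phenyl]-6-{(E)-2-[3,4-bis(TBS-oxy)phenyl]ethenyl}-3-{2-oxo-4-[2-(trimethylsilyl)ethoxy]-2H-pyran-6-yl}-2,3-dihydro-4H-furo[3,2-c]pyran-4-one, via pyranone oxadiene 14 (not isolated), via sulfinic acid adduct 15 (not isolated), via sulfonium benzylide 16 (not isolated)
Conditions: 5 (1.05 equiv), 7 (1.0 equiv), p-TolSO2H (1.3 equiv), EDDA (10 mol %), 4 Å MS, CH2Cl2, rt, until 7 is consumed; then 13 (1.3 equiv), MeCN, Cs2CO3 (4 equiv), −30 to 0 °C; then DBU (0.2 equiv), 0 °C, brief
Reagents that add atoms: none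
Why: Proposed new method: in the first stage EDDA-catalysed Knoevenagel condensation of C3 of 5 with aldehyde 7 (the limiting component) forms the C3–C3a bond and oxadiene 14, which the sulfinic acid traps by sulfa-Michael addition as adduct 15, so that neither free aldehyde, which the benzylide would epoxidise, nor the 2:1 bis-pyranone adduct remains when base is added; Cs2CO3 then turns 15 into its enolate, which loses sulfinate (E1cB) and releases 14 gradually, and deprotonates 13 to benzylide 16, whose carbon adds to the doubly activated exocyclic carbon of 14 (C2–C3 bond) to give a betaine with its charge in the pyran-2,4-dione enolate, after which the 4-oxygen of that enolate displaces the thiolane at the benzylic carbon (O1–C2 bond). The closest known reaction types are the three-component sulfonylalkylation of cyclic 1,3-dicarbonyl enols, the formal [4+1] annulation of sulfonium and ammonium ylides with 2-alkylidene-1,3-dicarbonyls and with ortho-quinone methides released by base from α-sulfonylalkyl precursors, and Corey–Chaykovsky-type benzylidene transfer from C2-symmetric thiolanium salts to aldehydes, but a chiral semi-stabilised benzylide has not been combined with a pyranone oxadiene of this kind. The dihydrofuran ring closes in a 5-exo-tet SN2 mode with inversion at the benzylic carbon, and if 3-exo-tet C-alkylation intervened, the donor–acceptor cyclopropane would be expected to undergo Cloke–Wilson ring expansion to the same ring. C2 is controlled by the thiolane, whose 2,5-methyl groups expose one face of the ylide carbon, followed by the stereospecific inversion, and C3 is controlled relative to C2 by closure of the anti betaine and, for any cis isomer, by DBU epimerisation of the C3–H (vinylogous to the lactone carbonyl of the alkoxypyranone) to the more stable trans ring. The step needs 1,4-addition at the exocyclic carbon in preference to the styryl terminus, closure through the 4-oxygen in preference to the lactone carbonyl oxygen (favoured because it keeps the conjugated 2-pyranone) and clean SN2 character at the electron-rich benzylic carbon, which the silylated phenols support by suppressing quinone methide formation.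

Step 12
Reactants: 17 tetra-O-TBS, 4-O-(2-trimethylsilylethyl) hypholomine B
Product: 18 hypholomine B, (2S,3S)-2-(3,4-dihydroxyphenyl)-6-[(E)-2-(3,4-dihydroxyphenyl)ethenyl]-3-(4-hydroxy-2-oxo-2H-pyran-6-yl)-2,3-dihydro-4H-furo[3,2-c]pyran-4-one
Conditions: TBAF/AcOH (1:1, 8 equiv), degassed THF, 0 °C to rt; aq. citric acid work-up
Reagents that add atoms: none
Why: Fluoride-induced desilylation should cleave the four aryl silyl ethers and, by β-elimination of ethene, the 2-(trimethylsilyl)ethyl vinylogous ester, while the acetic acid buffer keeps the phenols protonated so that neither quinone-methide ring opening at C2 nor enolisation at C3 is promoted and the (2S,3S) configuration is kept.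

**Compound list**
1 | 3,4-dihydroxybenzaldehyde | O=Cc1ccc(O)c(O)c1 | starting material
2 | 3,4-bis(tert-butyldimethylsilyloxy)benzaldehyde | O=Cc1ccc(O[Si](C)(C)C(C)(C)C)c(O[Si](C)(C)C(C)(C)C)c1 | intermediate
3 | 4-hydroxy-6-methyl-2H-pyran-2-one (triacetic acid lactone) | Cc1cc(O)cc(=O)o1 | starting material
4 | racemic 6-{2-[3,4-bis(TBS-oxy)phenyl]-2-hydroxyethyl}-4-hydroxy-2H-pyran-2-one | O=c1cc(O)cc(CC(O)c2ccc(O[Si](C)(C)C(C)(C)C)c(O[Si](C)(C)C(C)(C)C)c2)o1 | intermediate
5 | 6-{(E)-2-[3,4-bis(TBS-oxy)phenyl]ethenyl}-4-hydroxy-2H-pyran-2-one (3',4'-bis-O-TBS hispidin) | O=c1cc(O)cc(/C=C/c2ccc(O[Si](C)(C)C(C)(C)C)c(O[Si](C)(C)C(C)(C)C)c2)o1 | intermediate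
6 | 6-methyl-4-[2-(trimethylsilyl)ethoxy]-2H-pyran-2-one | Cc1cc(OCC[Si](C)(C)C)cc(=O)o1 | intermediate
7 | 2-oxo-4-[2-(trimethylsilyl)ethoxy]-2H-pyran-6-carbaldehyde | O=Cc1cc(OCC[Si](C)(C)C)cc(=O)o1 | intermediate
8 | (2R,5R)-hexane-2,5-diol | C[C@@H](O)CC[C@@H](C)O | starting material
9 | (2R,5R)-hexane-2,5-diyl dimethanesulfonate | C[C@@H](OS(C)(=O)=O)CC[C@@H](C)OS(C)(=O)=O | intermediate
10 | (2S,5S)-2,5-dimethylthiolane | C[C@H]1CC[C@H](C)S1 | intermediate
11 | [3,4-bis(TBS-oxy)phenyl]methanol | OCc1ccc(O[Si](C)(C)C(C)(C)C)c(O[Si](C)(C)C(C)(C)C)c1 | intermediate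
12 | 4-(bromomethyl)-1,2-bis(TBS-oxy)benzene | BrCc1ccc(O[Si](C)(C)C(C)(C)C)c(O[Si](C)(C)C(C)(C)C)c1 | intermediate
13 | (2S,5S)-1-[3,4-bis(TBS-oxy)benzyl]-2,5-dimethylthiolan-1-ium tetrafluoroborate | C[C@H]1CC[C@H](C)[S+]1Cc1ccc(O[Si](C)(C)C(C)(C)C)c(O[Si](C)(C)C(C)(C)C)c1.F[B-](F)(F)F | intermediate
14 | 6-{(E)-2-[3,4-bis(TBS-oxy)phenyl]ethenyl}-3-({2-oxo-4-[2-(trimethylsilyl)ethoxy]-2H-pyran-6-yl}methylidene)-2H-pyran-2,4(3H)-dione (oxadiene, exocyclic alkene geometry undefined, not isolated) | O=C1C=C(/C=C/c2ccc(O[Si](C)(C)C(C)(C)C)c(O[Si](C)(C)C(C)(C)C)c2)OC(=O)C1=Cc1cc(OCC[Si](C)(C)C)cc(=O)o1 | intermediate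
15 | racemic 6-{(E)-2-[3,4-bis(TBS-oxy)phenyl]ethenyl}-4-hydroxy-3-[(4-methylbenzenesulfonyl){2-oxo-4-[2-(trimethylsilyl)ethoxy]-2H-pyran-6-yl}methyl]-2H-pyran-2-one (sulfinic acid adduct of the oxadiene, not isolated) | O=c1oc(/C=C/c2ccc(O[Si](C)(C)C(C)(C)C)c(O[Si](C)(C)C(C)(C)C)c2)cc(O)c1C(c1cc(OCC[Si](C)(C)C)cc(=O)o1)S(=O)(=O)c1ccc(C)cc1 | intermediate
16 | (2S,5S)-2,5-dimethylthiolan-1-ium-1-yl [3,4-bis(TBS-oxy)phenyl]methanide (sulfonium benzylide, not isolated) | C[C@H]1CC[C@H](C)[S+]1[CH-]c1ccc(O[Si](C)(C)C(C)(C)C)c(O[Si](C)(C)C(C)(C)C)c1 | intermediate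
17 | (2S,3S)-2-[3,4-bis(TBS-oxy)phenyl]-6-{(E)-2-[3,4-bis(TBS-oxy)phenyl]ethenyl}-3-{2-oxo-4-[2-(trimethylsilyl)ethoxy]-2H-pyran-6-yl}-2,3-dihydro-4H-furo[3,2-c]pyran-4-one | O=c1cc(OCC[Si](C)(C)C)cc([C@H]2c3c(cc(/C=C/c4ccc(O[Si](C)(C)C(C)(C)C)c(O[Si](C)(C)C(C)(C)C)c4)oc3=O)O[C@@H]2c2ccc(O[Si](C)(C)C(C)(C)C)c(O[Si](C)(C)C(C)(C)C)c2)o1 | intermediate
18 | hypholomine B | O=c1cc(O)cc([C@H]2c3c(cc(/C=C/c4ccc(O)c(O)c4)oc3=O)O[C@@H]2c2ccc(O)c(O)c2)o1 | target

**Totals**
Total step count: 12.
Longest linear sequence: 6 steps (steps 1, 8, 9, 10, 11, 12; the hispidin branch, steps 1, 2, 3, 11, 12, is one step shorter).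

**Steps most likely to fail**

Step 11. The Knoevenagel stage may stall at the 2:1 bis-pyranone adduct, and the released sulfinate may benzylate at the expense of the sulfonium salt. The ylide may show poor facial selectivity, the ring closure at the electron-rich benzylic carbon may drift towards ionisation and lose the C2 configuration, or closure may go through the lactone oxygen. The fallback uses known chemistry, sets out from 5 and comes back at 17. Part of 5 would be O-alkylated under Mitsunobu conditions (TMSCH2CH2OH, PPh3, DIAD) to 6-{(E)-2-[3,4-bis(TBS-oxy)phenyl]ethenyl}-4-[2-(trimethylsilyl)ethoxy]-2H-pyran-2-one F1. Oxidative radical [3+2] annulation of 5 onto the styryl alkene of F1 (3 equiv) with Mn(OAc)3·2H2O in AcOH at 40 °C is a known dihydrofuran synthesis from 1,3-dicarbonyl enols and conjugated alkenes. The C3 radical of 5 should add at the alkene carbon next to the pyranone, and the benzylic radical, once oxidised, should be captured by the 4-oxygen, giving the trans ring as a racemate, that is 17 together with its (2R,3R)-enantiomer F2. Preparative HPLC on a chiral stationary phase would then deliver 17.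

Step 12. Cleavage of the 2-(trimethylsilyl)ethyl vinylogous ester may stay incomplete under buffered fluoride, and less buffered fluoride would risk base-induced ring opening at C2, enolisation at C3 and air oxidation of the catecholates. The fallback sets out from 17 and comes back at 18. Acidolysis of the 2-(trimethylsilyl)ethyl group (TFA, CH2Cl2, 0 °C), which aryl silyl ethers tolerate, would give (2S,3S)-2-[3,4-bis(TBS-oxy)phenyl]-6-{(E)-2-[3,4-bis(TBS-oxy)phenyl]ethenyl}-3-(4-hydroxy-2-oxo-2H-pyran-6-yl)-2,3-dihydro-4H-furo[3,2-c]pyran-4-one F3. The four phenolic silyl ethers would then be removed under weakly acidic conditions with KHF2 in degassed MeOH at rt to give 18.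

Step 5. The hot, wet selenium conditions may cleave the 2-(trimethylsilyl)ethyl group or carry the oxidation on to the carboxylic acid. The fallback sets out from 6 and comes back at 7. Wohl–Ziegler bromination of the 6-methyl group (NBS, dibenzoyl peroxide cat., PhCF3, reflux), known for 4-alkoxy-6-methyl-2-pyranones, would give 6-(bromomethyl)-4-[2-(trimethylsilyl)ethoxy]-2H-pyran-2-one F4. A Kornblum-type oxidation of the bromide with N-methylmorpholine N-oxide (MeCN, 4 Å MS, rt), through the alkoxyammonium salt, would then give aldehyde 7 under neutral conditions.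

**Further compounds**
F1 | step 11 | 6-{(E)-2-[3,4-bis(TBS-oxy)phenyl]ethenyl}-4-[2-(trimethylsilyl)ethoxy]-2H-pyran-2-one | O=c1cc(OCC[Si](C)(C)C)cc(/C=C/c2ccc(O[Si](C)(C)C(C)(C)C)c(O[Si](C)(C)C(C)(C)C)c2)o1
F2 | step 11 | (2R,3R)-enantiomer of compound 17 | O=c1cc(OCC[Si](C)(C)C)cc([C@@H]2c3c(cc(/C=C/c4ccc(O[Si](C)(C)C(C)(C)C)c(O[Si](C)(C)C(C)(C)C)c4)oc3=O)O[C@H]2c2ccc(O[Si](C)(C)C(C)(C)C)c(O[Si](C)(C)C(C)(C)C)c2)o1
F3 | step 12 | (2S,3S)-2-[3,4-bis(TBS-oxy)phenyl]-6-{(E)-2-[3,4-bis(TBS-oxy)phenyl]ethenyl}-3-(4-hydroxy-2-oxo-2H-pyran-6-yl)-2,3-dihydro-4H-furo[3,2-c]pyran-4-one | O=c1cc(O)cc([C@H]2c3c(cc(/C=C/c4ccc(O[Si](C)(C)C(C)(C)C)c(O[Si](C)(C)C(C)(C)C)c4)oc3=O)O[C@@H]2c2ccc(O[Si](C)(C)C(C)(C)C)c(O[Si](C)(C)C(C)(C)C)c2)o1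
F4 | step 5 | 6-(bromomethyl)-4-[2-(trimethylsilyl)ethoxy]-2H-pyran-2-one | BrCc1cc(OCC[Si](C)(C)C)cc(=O)o1
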